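The constants used here are invented; what happens was integrated by code.

Slowness of addition is what separates the flasks below: beta gets everything at once, while eta and gamma each receive one charge slowly over 25 h.

    starting complex + incoming ligand ⇌ leaving ligand + complex with one exchanged (K1 = 2.7, k1 = 26.2 M⁻¹ h⁻¹)
    complex with one exchanged + incoming ligand ⇌ leaving ligand + complex with two exchanged (K2 = 14.1, k2 = 32.8 M⁻¹ h⁻¹)
    starting complex + complex with two exchanged ⇌ idle adduct, settled at all times (K3 = 204 M⁻¹)
    2 starting complex → homo dimer (k4 = 7.16 M⁻¹ h⁻¹)

common to all: leaving ligand 0.140 M; time 2.5 d

|  | starting complex | incoming ligand | remark |
|---|---|---|---|
| beta | 0.14 M | 0.0700 M | everything together at the start |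
| eta | 0.14 M (fed, over 25 h) | 0.0700 M | all else is in the flask from the start; the feed brings no volume worth counting |
| gamma | 0.14 M | 0.0700 M (fed, over 25 h) | all else is in the flask from the start; the feed brings no volume worth counting |

* the best flask by amount of complex with two exchanged, in percent of the starting complex charged; "all alike" if 1.5 percentage points covers them all (beta / eta / gamma / all alike)
* amount of complex with two exchanged at the end, in percent of the starting complex charged, beta
* amount of complex with two exchanged at the end, in percent of the starting complex charged, eta
* amount of complex with two exchanged at the end, in percent of the starting complex charged, gamma

- percentages count the starting complex that a species holds: one idle adduct or homo dimer counts as two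
- complex with two exchanged is meant together with its idle adduct
- where a step has two of a species, its rate is k times that concentration squared, and two are used at each turn
- in an amount of complex with two exchanged, one idle adduct counts as one complex with two exchanged
- run time (beta): 2.5 d

Turn the question round and ask what would have to be true for gamma to beat eta. Starting complex leaves by two paths, and the dimer step is second order in c(starting complex) while the exchange is first order in it, so with c(incoming ligand) held, a higher c(starting complex) tilts its loss towards the dimer. Beta opens at 1.09 for twice the dimer constant times c(starting complex), divided by the first exchange constant times c(incoming ligand): this is the branch ratio, a selectivity factor, and the paths in beta start about even. My test of the opposite outcome is whether gamma's opening ratio lies below eta's, which is a test of the opening and not a condition on the end.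

I reckon eta by letting the first exchange take up the starting complex as it arrives, with the ligand at its charge, which gives 0.0238. In gamma the starting complex stands at its charge and the ligand is taken up as it arrives, which gives 100. Gamma opens 4202 times higher than eta, so my order is eta, beta, gamma. This reckoning covers the opening alone, ignores the way back and gives no percentages.

The forecast gives 10.3 % for beta, 11.4 % for eta and 5.2 % for gamma, “making eta narrowly the best and gamma clearly the worst”.

The flasks give 9.89 % for beta, 11.4 % for eta and 4.46 % for gamma, so eta is best, as forecast. Shortening gamma's feed to 0.104 d gives 8.92 %, still less than eta, so that change does not overturn the forecast. Eta's means over the first 25 h, 0.0129 M and 0.0298 M, give a branch ratio of 0.236, ten times my opening value but below beta's opening value.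

Gamma with 0.28 M of incoming ligand opens at 25.1, lower than gamma but still favouring the dimer. That flask ends with 14.4 % of complex with two exchanged and 83.8 % as homo dimer, and its amount of complex with two exchanged is more than eta's 11.4 % although its opening ratio stands far above eta's, so here a higher opening ratio did not go with a lower amount.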